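A one-step world keeps its Qo; the winter and spring runs at 20 °C do not, for their Qo sinks from the first reading to a floor.

| flask | Gy | Aj | temperature | remark | time |
|---|---|---|---|---|---|
| dusk | 10 mM | 18 mM | 5 °C | run made earlier |  |
| winter | 5 mM | 18 mM | 20 °C | run made earlier |  |
| midnight | 7.5 mM | 18 mM | 5 °C | run made earlier |  |
| spring | 10 mM | 9 mM | 20 °C | run made earlier |  |
| teal | 10 mM | 18.0 mM | 20 °C | everything together at the start | 15 h |
| blue | 10 mM | 18.0 mM (in portions, 5, over 10 h) | 20 °C | first portion at the start, last at 10 h | 15 h |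
| green | 10 mM | 18.0 mM (fed, over 10 h) | 20 °C | all else is in the flask from the start; the feed brings no volume worth counting | 15 h |
| ochre | 10 mM | 18.0 mM (fed, over 10 h) |  | the addition at −10 °C, then warmed to 20 °C; the feed brings no volume worth counting | 15 h |

| run | time / h | Qo / % | Gy / % |
|---|---|---|---|
| dusk | 2.00 | 36.2 | 0 |
| dusk | 5.00 | 43.6 | 0 |
| dusk | 8.00 | 40.9 | 0 |
| dusk | 12.0 | 37.0 | 0 |
| dusk | 20.0 | 31.4 | 0 |
| winter | 4.00 | 35.2 | 0.3 |
| winter | 8.00 | 24.4 | 0.2 |
| winter | 10.0 | 23.1 | 1.0 |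
| winter | 15.0 | 20.0 | 0.2 |
| winter | 20.0 | 21.2 | 0.6 |
| midnight | 3.00 | 48.6 | 0 |
| midnight | 10.0 | 45.1 | 0 |
| midnight | 15.0 | 40.7 | 0 |
| midnight | 25.0 | 33.9 | 0 |
| midnight | 40.0 | 26.5 | 0.5 |
| spring | 1.33 | 32.2 | 1.0 |
| spring | 2.50 | 27.5 | 0 |
| spring | 5.00 | 17.8 | 0.7 |
| spring | 10.0 | 12.4 | 0.2 |
| spring | 20.0 | 13.1 | 0.8 |

(each reading ± 0.5 percentage points)

1. which flask leads in amount of Qo, in percent of the Gy charged ("all alike" within 1.5 percentage points) (teal / blue / green / ochre / all alike)
2. how much Qo is there at the end, in percent of the Gy charged: teal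
3. how much Qo is there at the end, in percent of the Gy charged: blue
4. how much Qo is there at the end, in percent of the Gy charged: green
5. how much Qo is there at the end, in percent of the Gy charged: ochre



For whoever takes over the bench: spring reads 1.0 % of its Gy at 1.33 h, so teal, with the same Gy, should read as low when they come, and the question is what share of the Qo made stays Qo. Winter gives the reckoning:

floor, mean of the last two readings: 20.6 %
fall of the excess over the floor: 0.337 h⁻¹, half-life 2.06 h
all Qo made, excess run back to the start: 76.7 %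
floor over all Qo made: 0.269

This ratio, the back rate of the loss of Qo divided by the sum of its two rates, is the kept share (an equilibrium fraction); time drops out of it.

Spring's floor of 12.8 % divided by the kept share means 47.5 % made. Teal has spring's Gy and winter's Aj, so this reckoning takes the middle of the two amounts made:

teal: 16.7 %

Its 15 h lies well beyond the half-life, so teal should stand near its floor.

Don't feed the Aj. Spring had less Aj per Gy than winter and made less Qo. A feed starts lower still, so this reckoning puts blue, green and ochre under 12.8 %, with teal ahead.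

The forecast differs: green leads, with teal 5 %, blue 13 %, green 20 %, ochre 8 %, on the ground that “Feeding keeps the intermediate dilute, raising the initial yield”.

The flasks give teal 15.6 %, blue 9.00 %, green 7.87 % and ochre 8.68 %, so teal leads.

    GyAj → Qo (k = 0.00150 s⁻¹, Ea = 85.0 kJ mol⁻¹)
    Qo ⇌ Ux (K = 2.70, k = 6.70 × 10⁻⁵ s⁻¹, Ea = 99.0 kJ mol⁻¹, ΔH = 13.0 kJ mol⁻¹)
    2 Gy → Yx (k = 0.00800 M⁻¹ s⁻¹, Ea = 70.0 kJ mol⁻¹)
    Gy + Aj → GyAj (k = 0.230 M⁻¹ s⁻¹, Ea = 46.0 kJ mol⁻¹)
    Gy + GyAj → GyGyAj (k = 0.360 M⁻¹ s⁻¹, Ea = 39.0 kJ mol⁻¹)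
    (constants at 20 °C)

After 150 h teal holds 15.3 % Qo beside 41.4 % Ux, and the kept share times their sum gives 15.3 %. The neighbour, teal repeated at 35 °C, holds 51.7 % Ux at 15.0 h, and the same reckoning on its Qo plus Ux gives 17.9 %. That flask holds less Qo than this, namely 14.8 %, a kept share of 0.223.

All runs are simulated with made-up constants.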